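**Plan**

1. Arene numbering: C1 carries the C17 chain, C2–H, C3–OH, C4–H, C5–OH, C6–OAc. The C6 oxygen is para to the C3 oxygen and has a further oxygen beside it at C5. This hydroquinone pattern, with the hindered oxygen already acylated, is what ring expansion of a 4-acetoxy-3-alkoxy-4-(alk-1-en-2-yl)cyclobut-2-enone delivers, so the benzene ring itself is disconnected.
2. Cuts, in retrosynthetic order: the C5 O–H back to a tert-butyl ether; the arene C2–C3 bond (back to the four-membered ring); the bond from the acetoxy-bearing cyclobutenone carbon to the alkenyl group together with the O–acetyl bond; the C–Br bond and the terminal alkyne carbon of the side chain.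
3. Forward: linoleic acid is taken to the aldehyde, homologated by one carbon to the terminal alkyne and bromoborated to the 2-bromo-1-alkene. Di-tert-butyl squarate is reduced and rearranged to tert-butyl semisquarate.
4. The alkenyllithium adds to the semisquarate and the alkoxide is capped with acetic anhydride. Heating then builds the only ring, the benzene ring, and cold acid frees the C5 hydroxyl.
5. Stereochemistry: the target has no stereocentre. Both Z alkenes come unchanged from linoleic acid, and the single stereocentre of the racemic cyclobutenone is erased when the ring opens.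

Key step: step 8

**Route**

Step 1
Reactants: 1 linoleic acid ((9Z,12Z)-octadeca-9,12-dienoic acid)
Product: 2 linoleyl alcohol ((9Z,12Z)-octadeca-9,12-dien-1-ol)
Conditions: LiAlH4, THF, 0 °C to rt
Reagents that add atoms: none
Why: Hydride reduction of a carboxylic acid with LiAlH4 should give the primary alcohol while the isolated, non-conjugated Z alkenes are inert to the reagent.

Step 2
Reactants: 2 linoleyl alcohol
Product: 3 linoleyl aldehyde ((9Z,12Z)-octadeca-9,12-dienal)
Conditions: Dess–Martin periodinane, CH2Cl2, 0 °C to rt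
Reagents that add atoms: none
Why: Dess–Martin oxidation should stop at the aldehyde under neutral, anhydrous conditions that neither over-oxidise nor isomerise the skipped diene.

Step 3
Reactants: 3 linoleyl aldehyde; 4 dimethyl (1-diazo-2-oxopropyl)phosphonate
Product: 5 (10Z,13Z)-nonadeca-10,13-dien-1-yne
Conditions: K2CO3, MeOH, 0 °C to rt
Reagents that add atoms: 4 dimethyl (1-diazo-2-oxopropyl)phosphonate, COP(=O)(OC)C(=[N+]=[N-])C(C)=O (supplies the terminal alkyne carbon)
Why: In the Ohira–Bestmann (Seyferth–Gilbert) homologation, methanolysis of 4 frees the diazomethylphosphonate anion, whose Horner–Wadsworth–Emmons addition, loss of N2 and 1,2-hydrogen shift should turn the aldehyde into the terminal alkyne under base too mild to move the Z alkenes.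

Step 4
Reactants: 5 (10Z,13Z)-nonadeca-10,13-dien-1-yne
Product: 7 (10Z,13Z)-2-bromononadeca-1,10,13-triene, via (Z)-2-bromoalkenyl-9-BBN 6 (not isolated)
Conditions: B-Br-9-BBN, CH2Cl2, 0 °C; then AcOH, 0 °C to rt
Reagents that add atoms: B-bromo-9-borabicyclo[3.3.1]nonane, BrB1C2CCCC1CCC2
Why: Haloboration with B-bromo-9-BBN should add B–Br syn and Markovnikov to the terminal alkyne only (the reagent has no B–H and does not add to internal alkenes), and protodeboronation with acetic acid then leaves the 2-bromo-1-alkene.

Step 5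
Reactants: 8 di-tert-butyl squarate (3,4-di-tert-butoxycyclobut-3-ene-1,2-dione)
Product: 9 2,3-di-tert-butoxy-4-hydroxycyclobut-2-en-1-one (racemic)
Conditions: LiAlH(OtBu)3, THF, −78 to 0 °C
Reagents that add atoms: none
Why: Monoreduction with the bulky, mild hydride LiAlH(OtBu)3 should deliver one hydride 1,2 to one of the two equivalent carbonyls, as known for dialkyl squarates, and the racemic carbinol centre formed is removed in step 6.

Step 6
Reactants: 9 2,3-di-tert-butoxy-4-hydroxycyclobut-2-en-1-one
Product: 11 3-tert-butoxycyclobut-3-ene-1,2-dione (tert-butyl semisquarate), via allylic trifluoroacetate 10 (not isolated)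
Conditions: (CF3CO)2O, 2,6-lutidine, CH2Cl2, −78 to 0 °C
Reagents that add atoms: none
Why: In this anhydride-induced rearrangement of a squarate adduct to a cyclobutenedione, trifluoroacetylation and ionisation give an alkoxy-stabilised cyclobutenyl cation that loses its tert-butyl group as isobutene to unveil the second carbonyl, while the hindered base scavenges the acid and so protects the remaining tert-butyl vinylogous ester.

Step 7
Reactants: 7 (10Z,13Z)-2-bromononadeca-1,10,13-triene; 11 3-tert-butoxycyclobut-3-ene-1,2-dione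
Product: 14 2-tert-butoxy-1-[(10Z,13Z)-nonadeca-1,10,13-trien-2-yl]-4-oxocyclobut-2-en-1-yl acetate (racemic), via alkenyllithium 12 (not isolated), via lithium alkoxide 13 (not isolated)
Conditions: t-BuLi (2 equiv), Et2O, −78 °C; cannulate into 11, THF, −78 °C; then Ac2O, −78 to −20 °C
Reagents that add atoms: acetic anhydride, CC(=O)OC(C)=O
Why: Lithium–bromine exchange gives the alkenyllithium, 1,2-addition should take place at the ketone-like carbonyl next to the tert-butoxy-bearing carbon because the other carbonyl is a deactivated vinylogous ester, and O-acylation of the tertiary lithium alkoxide in the cold fixes the acetate before the alkoxide can ring-open, the new quaternary centre being racemic and destroyed in step 8.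

Step 8
Reactants: 14 2-tert-butoxy-1-[(10Z,13Z)-nonadeca-1,10,13-trien-2-yl]-4-oxocyclobut-2-en-1-yl acetate
Product: 17 2-tert-butoxy-6-[(8Z,11Z)-heptadeca-8,11-dien-1-yl]-4-hydroxyphenyl acetate, via (Z)-dienylketene 15 (not isolated), via cyclohexadienone 16 (not isolated)
Conditions: PhMe (degassed, 0.02 M), 110 °C, Ar
Reagents that add atoms: none
Why: Heating should break the bond between the carbonyl carbon and the acetoxy-bearing carbon in a conrotatory 4π electrocyclic opening to (Z)-dienylketene 15, whose 6π electrocyclisation joins the terminal CH2 of the 1,1-disubstituted alkene to the ketene carbon (the arene C2–C3 bond) and gives cyclohexadienone 16, which enolises to the phenol. The closest known reaction is the Moore ring expansion of 4-alkenyl-4-hydroxy-, 4-alkoxy- and 4-silyloxycyclobutenones to hydroquinone derivatives, applied here to the O-acetyl carbinol. The six-membered carbocycle closes by a thermal 6π electrocyclisation of the ketene C=C, the enol-ether C=C and the alkene, not by a polar cyclisation. No stereocentre is created, and the one stereocentre of racemic 14 disappears in the ring opening. The step needs torquoselectivity, with the alkenyl group turning inward toward the ketene; this is secured by the acetoxy oxygen, a lone-pair donor that prefers outward rotation, and by the reversibility of the opening, which returns a wrongly opened ketene to 14. Regiochemistry is fixed by connectivity, since the carbinol oxygen becomes the acetylated C6 oxygen, the ketene oxygen the free C3 hydroxyl, the semisquarate oxygen the C5 tert-butyl ether and the alkene carbons C1 and C2, while the skipped Z,Z-diene is a spectator in degassed toluene.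

Step 9
Reactants: 17 2-tert-butoxy-6-[(8Z,11Z)-heptadeca-8,11-dien-1-yl]-4-hydroxyphenyl acetate
Product: 18 ardisiphenol C (2-[(8Z,11Z)-heptadeca-8,11-dien-1-yl]-4,6-dihydroxyphenyl acetate)
Conditions: CF3CO2H, CH2Cl2, 0 °C
Reagents that add atoms: none
Why: Acidolysis of the aryl tert-butyl ether (ionisation to the tert-butyl cation, lost as isobutene) should free the C5 hydroxyl, while the aryl acetate and the Z alkenes tolerate brief cold acid and a non-basic work-up avoids acetyl migration between the neighbouring C6 and C5 oxygens.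

**Compound list**

1 | linoleic acid, (9Z,12Z)-octadeca-9,12-dienoic acid | CCCCC/C=C\C/C=C\CCCCCCCC(=O)O | starting material
2 | linoleyl alcohol, (9Z,12Z)-octadeca-9,12-dien-1-ol | CCCCC/C=C\C/C=C\CCCCCCCCO | intermediate
3 | linoleyl aldehyde, (9Z,12Z)-octadeca-9,12-dienal | CCCCC/C=C\C/C=C\CCCCCCCC=O | intermediate
4 | dimethyl (1-diazo-2-oxopropyl)phosphonate | COP(=O)(OC)C(=[N+]=[N-])C(C)=O | starting material
5 | (10Z,13Z)-nonadeca-10,13-dien-1-yne | CCCCC/C=C\C/C=C\CCCCCCCC#C | intermediate
6 | B-[(1Z,10Z,13Z)-2-bromononadeca-1,10,13-trien-1-yl]-9-borabicyclo[3.3.1]nonane (formed and consumed in step 4) | CCCCC/C=C\C/C=C\CCCCCCC/C(Br)=C/B1C2CCCC1CCC2 | intermediate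
7 | (10Z,13Z)-2-bromononadeca-1,10,13-triene | CCCCC/C=C\C/C=C\CCCCCCCC(Br)=C | intermediate
8 | di-tert-butyl squarate, 3,4-di-tert-butoxycyclobut-3-ene-1,2-dione | CC(C)(C)OC1=C(OC(C)(C)C)C(=O)C1=O | starting material
9 | 2,3-di-tert-butoxy-4-hydroxycyclobut-2-en-1-one (racemic) | CC(C)(C)OC1=C(OC(C)(C)C)C(O)C1=O | intermediate
10 | 2,3-di-tert-butoxy-4-oxocyclobut-2-en-1-yl trifluoroacetate (racemic; formed and consumed in step 6) | CC(C)(C)OC1=C(OC(C)(C)C)C(OC(=O)C(F)(F)F)C1=O | intermediate
11 | 3-tert-butoxycyclobut-3-ene-1,2-dione (tert-butyl semisquarate) | CC(C)(C)OC1=CC(=O)C1=O | intermediate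
12 | [(10Z,13Z)-nonadeca-1,10,13-trien-2-yl]lithium (formed and consumed in step 7) | CCCCC/C=C\C/C=C\CCCCCCCC([Li])=C | intermediate
13 | lithium 2-tert-butoxy-1-[(10Z,13Z)-nonadeca-1,10,13-trien-2-yl]-4-oxocyclobut-2-en-1-olate (racemic; formed and consumed in step 7) | CCCCC/C=C\C/C=C\CCCCCCCC(=C)C1(O[Li])C(OC(C)(C)C)=CC1=O | intermediate
14 | 2-tert-butoxy-1-[(10Z,13Z)-nonadeca-1,10,13-trien-2-yl]-4-oxocyclobut-2-en-1-yl acetate (racemic) | CCCCC/C=C\C/C=C\CCCCCCCC(=C)C1(OC(C)=O)C(OC(C)(C)C)=CC1=O | intermediate
15 | (3Z,13Z,16Z)-4-acetoxy-3-tert-butoxy-5-methylidenedocosa-1,3,13,16-tetraen-1-one (dienylketene; formed and consumed in step 8) | CCCCC/C=C\C/C=C\CCCCCCCC(=C)/C(OC(C)=O)=C(\C=C=O)OC(C)(C)C | intermediate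
16 | 4-acetoxy-3-tert-butoxy-5-[(8Z,11Z)-heptadeca-8,11-dien-1-yl]cyclohexa-2,4-dien-1-one (formed and consumed in step 8) | CCCCC/C=C\C/C=C\CCCCCCCC1=C(OC(C)=O)C(OC(C)(C)C)=CC(=O)C1 | intermediate
17 | 2-tert-butoxy-6-[(8Z,11Z)-heptadeca-8,11-dien-1-yl]-4-hydroxyphenyl acetate | CCCCC/C=C\C/C=C\CCCCCCCc1cc(O)cc(OC(C)(C)C)c1OC(C)=O | intermediate
18 | ardisiphenol C, 2-[(8Z,11Z)-heptadeca-8,11-dien-1-yl]-4,6-dihydroxyphenyl acetate | CCCCC/C=C\C/C=C\CCCCCCCc1cc(O)cc(O)c1OC(C)=O | target

**Step count**

Total: 9 steps. Longest linear sequence: 7 steps (steps 1, 2, 3, 4, 7, 8, 9 from linoleic acid); the squarate branch (steps 5 and 6) joins at step 7.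

**Steps most likely to fail, with fallbacks**

Step 8. Acetoxy is a weaker lone-pair donor than the hydroxyl, alkoxy or silyloxy groups usual in this ring expansion. The opening may therefore become slow enough that thermal loss of isobutene from the tert-butyl enol ether competes. Opening with the acetoxy group turned inward would lead to acyl transfer onto the ketene instead of 6π closure. The fallback sets out from lithium alkoxide 13 and comes back at 17.
- The alkoxide is quenched with Me3SiCl instead of Ac2O to give the trimethylsilyl ether 3-tert-butoxy-4-[(10Z,13Z)-nonadeca-1,10,13-trien-2-yl]-4-(trimethylsilyloxy)cyclobut-2-en-1-one F1, the classical substrate type.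
- Heating F1 in degassed toluene should give the ring-expanded 3-tert-butoxy-5-[(8Z,11Z)-heptadeca-8,11-dien-1-yl]-4-(trimethylsilyloxy)phenol F2.
- Methanol with a trace of citric acid removes the labile aryl trimethylsilyl group to give the hydroquinone 2-tert-butoxy-6-[(8Z,11Z)-heptadeca-8,11-dien-1-yl]benzene-1,4-diol F3, kept under argon.
- t-BuMe2SiCl and imidazole should silylate only the unhindered C3 hydroxyl, giving 2-tert-butoxy-4-(tert-butyldimethylsilyloxy)-6-[(8Z,11Z)-heptadeca-8,11-dien-1-yl]phenol F4.
- Ac2O, Et3N and DMAP acetylate the hindered C6 hydroxyl to give 2-tert-butoxy-4-(tert-butyldimethylsilyloxy)-6-[(8Z,11Z)-heptadeca-8,11-dien-1-yl]phenyl acetate F5.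
- Bu4NF buffered with AcOH removes the aryl silyl ether to give 17. No free hydroxyl sits beside the acetate at this stage, so the acetyl group cannot migrate.

Step 7. Capping of the hindered tertiary lithium alkoxide may be slower than its alkoxide-accelerated ring opening once the mixture warms. Partial attack at the vinylogous ester carbonyl would also pass unseen through a one-pot sequence. The fallback sets out from lithium alkoxide 13 and comes back at 14.
- The cold mixture is quenched with aqueous NH4Cl and the tertiary alcohol 3-tert-butoxy-4-hydroxy-4-[(10Z,13Z)-nonadeca-1,10,13-trien-2-yl]cyclobut-2-en-1-one F6 is isolated and freed of any regioisomeric adduct by chromatography.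
- F6 is then acetylated as the neutral alcohol by nucleophilic catalysis (Ac2O, Et3N, DMAP, CH2Cl2, 0 °C) to give 14.

Step 4. The Lewis-acidic bromoborane, or HBr formed from it by adventitious moisture, may isomerise or hydrobrominate the skipped Z,Z-diene. Incomplete protodeboronation would leave boron-bound material. The fallback sets out from linoleic acid 1, needs no alkyne or bromide, and comes back at alkenyllithium 12.
- Excess MeLi in Et2O at 0 °C, followed by Me3SiCl and aqueous acid, converts the acid into the methyl ketone (10Z,13Z)-nonadeca-10,13-dien-2-one F7.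
- Condensation with 2,4,6-triisopropylbenzenesulfonyl hydrazide gives the trisylhydrazone N'-[(10Z,13Z)-nonadeca-10,13-dien-2-ylidene]-2,4,6-triisopropylbenzenesulfonohydrazide F8.
- A Shapiro reaction (n-BuLi, 2 equiv, THF, −78 to 0 °C) deprotonates at the methyl group and, after loss of sulfinate and N2, should give 12. This is added to 11 as in step 7, with extra Ac2O to allow for the sulfinate.

**Further compounds**

F1 | step 8 | 3-tert-butoxy-4-[(10Z,13Z)-nonadeca-1,10,13-trien-2-yl]-4-(trimethylsilyloxy)cyclobut-2-en-1-one (racemic) | CCCCC/C=C\C/C=C\CCCCCCCC(=C)C1(O[Si](C)(C)C)C(OC(C)(C)C)=CC1=O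
F2 | step 8 | 3-tert-butoxy-5-[(8Z,11Z)-heptadeca-8,11-dien-1-yl]-4-(trimethylsilyloxy)phenol | CCCCC/C=C\C/C=C\CCCCCCCc1cc(O)cc(OC(C)(C)C)c1O[Si](C)(C)C
F3 | step 8 | 2-tert-butoxy-6-[(8Z,11Z)-heptadeca-8,11-dien-1-yl]benzene-1,4-diol | CCCCC/C=C\C/C=C\CCCCCCCc1cc(O)cc(OC(C)(C)C)c1O
F4 | step 8 | 2-tert-butoxy-4-(tert-butyldimethylsilyloxy)-6-[(8Z,11Z)-heptadeca-8,11-dien-1-yl]phenol | CCCCC/C=C\C/C=C\CCCCCCCc1cc(O[Si](C)(C)C(C)(C)C)cc(OC(C)(C)C)c1O
F5 | step 8 | 2-tert-butoxy-4-(tert-butyldimethylsilyloxy)-6-[(8Z,11Z)-heptadeca-8,11-dien-1-yl]phenyl acetate | CCCCC/C=C\C/C=C\CCCCCCCc1cc(O[Si](C)(C)C(C)(C)C)cc(OC(C)(C)C)c1OC(C)=O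
F6 | step 7 | 3-tert-butoxy-4-hydroxy-4-[(10Z,13Z)-nonadeca-1,10,13-trien-2-yl]cyclobut-2-en-1-one (racemic) | CCCCC/C=C\C/C=C\CCCCCCCC(=C)C1(O)C(OC(C)(C)C)=CC1=O
F7 | step 4 | (10Z,13Z)-nonadeca-10,13-dien-2-one | CCCCC/C=C\C/C=C\CCCCCCCC(C)=O
F8 | step 4 | N'-[(10Z,13Z)-nonadeca-10,13-dien-2-ylidene]-2,4,6-triisopropylbenzenesulfonohydrazide | CCCCC/C=C\C/C=C\CCCCCCCC(C)=NNS(=O)(=O)c1c(C(C)C)cc(C(C)C)cc1C(C)C
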